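Assumption: labdane numbering (C-1 to C-20 of the parent diterpene skeleton) is used for atom labels in all cyclic compounds; geranial and Chan's diene are bought.

**Retrosynthetic overview**
1. Side chain last: target ⇐ vinyl addition to methyl ketone 17 ⇐ acetone aldol on the C-11 aldehyde 16.
2. Bridged δ-lactone (formed last of the rings) ⇐ Markovnikov hydro-acyloxylation of the exocyclic alkene of seco-diacid 13 by the C-2 acid.
3. Seco-diacid 13 ⇐ oxidative C-2/C-3 scission of ring A of the trans-decalin ketone 11; ring A is a temporary stereocontrol ring.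
4. Decalin 7 ⇐ one-operation epoxy-polyene bicyclization of acyclic 6: rings A and B form together and C-5, C-9, C-10 are set from C-6.
5. Acyclic 6 ⇐ geranial + Chan's diene by an asymmetric vinylogous aldol addition that sets C-6.

**Step 1**
Reactants: 1 geranial; 2 Chan's diene
Product: 4 methyl (5R,6E)-5-hydroxy-7,11-dimethyl-3-oxododeca-6,10-dienoate, via bis-silyl aldol adduct 3 (not isolated)
Conditions: Ti(OiPr)4 (10 mol%), (R)-BINOL (10 mol%; ligand antipode chosen to give 5R), 4 Å MS, THF, −78 → 0 °C; then 1 M HCl, THF, 0 °C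
Reagents that add atoms: none
Why: Titanium–BINOL-catalysed vinylogous Mukaiyama aldol addition of the terminal carbon of the diene to the aldehyde carbonyl (1,2-addition), in which the chiral titanium complex shields one face of the enal and sets the carbinol centre (later C-6) as R.

**Step 2**
Reactants: 4 methyl (5R,6E)-5-hydroxy-7,11-dimethyl-3-oxododeca-6,10-dienoate
Product: 5 methyl (5R,6E)-5-(tert-butyldimethylsilyloxy)-7,11-dimethyl-3-oxododeca-6,10-dienoate
Conditions: TBSCl, imidazole, DMF, 0 → 25 °C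
Reagents that add atoms: tert-butyldimethylsilyl chloride, CC(C)(C)[Si](C)(C)Cl
Why: Standard imidazole-mediated silylation of the secondary allylic alcohol, mild enough to avoid β-elimination next to the ketone and leaving the stereocentre untouched.

**Step 3**
Reactants: 5 methyl (5R,6E)-5-(tert-butyldimethylsilyloxy)-7,11-dimethyl-3-oxododeca-6,10-dienoate
Product: 6 methyl (5R,6E)-5-(tert-butyldimethylsilyloxy)-9-(3,3-dimethyloxiran-2-yl)-7-methyl-3-oxonon-6-enoate (both oxirane epimers)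
Conditions: mCPBA (1.0 equiv), NaHCO3, CH2Cl2, −20 °C
Reagents that add atoms: 3-chloroperbenzoic acid, O=C(OO)c1cccc(Cl)c1
Why: Prilezhaev epoxidation goes to the terminal trisubstituted alkene because the internal one is deactivated and shielded by the allylic silyloxy group; the new oxirane centre is not controlled and is erased in step 8.

**Step 4 (key step)**
Reactants: 6 methyl (5R,6E)-5-(tert-butyldimethylsilyloxy)-9-(3,3-dimethyloxiran-2-yl)-7-methyl-3-oxonon-6-enoate
Product: 7 methyl (5S,6R,9S,10R)-6-(tert-butyldimethylsilyloxy)-3-hydroxy-4,4,10-trimethyl-8-oxo-trans-decalin-9-carboxylate (both C-3 epimers)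
Conditions: MeAlCl2 (2 equiv), CH2Cl2, −78 °C; aq. NaHCO3
Reagents that add atoms: none
Why: Cationic epoxy-polyene bicyclization (van Tamelen–Corey type, antiperiplanar Stork–Eschenmoser additions) terminated by C-alkylation of the β-keto ester enol, in which the chair–chair transition state that keeps the 6-silyloxy group equatorial closes rings A and B at once and sets C-5 and C-10 (trans fusion) and the equatorial, epimerisable C-9 ester relative to C-6 for either oxirane epimer.

**Step 5**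
Reactants: 7 methyl (5S,6R,9S,10R)-6-(tert-butyldimethylsilyloxy)-3-hydroxy-4,4,10-trimethyl-8-oxo-trans-decalin-9-carboxylate
Product: 8 methyl (5S,6R,9R,10R)-6-(tert-butyldimethylsilyloxy)-3-hydroxy-4,4,10-trimethyl-8-methylidene-trans-decalin-9-carboxylate
Conditions: Zn, CH2Br2, TiCl4, THF/CH2Cl2, 0 → 25 °C
Reagents that add atoms: dibromomethane, BrCBr
Why: Takai–Lombardo methylenation uses a non-basic zinc/titanium methylene reagent that converts the hindered, enolisable C-8 ketone into the exocyclic alkene without epimerising C-9 or touching the ester.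

**Step 6**
Reactants: 8 methyl (5S,6R,9R,10R)-6-(tert-butyldimethylsilyloxy)-3-hydroxy-4,4,10-trimethyl-8-methylidene-trans-decalin-9-carboxylate
Product: 9 (5S,6R,9R,10S)-6-(tert-butyldimethylsilyloxy)-9-(hydroxymethyl)-4,4,10-trimethyl-8-methylidene-trans-decalin-3-ol
Conditions: LiAlH4, THF, 0 °C
Reagents that add atoms: none
Why: Hydride reduction of the ester to the C-11 primary alcohol removes the acidic allylic C-9 hydrogen problem before the basic step 9 and creates no stereocentre.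

**Step 7**
Reactants: 9 (5S,6R,9R,10S)-6-(tert-butyldimethylsilyloxy)-9-(hydroxymethyl)-4,4,10-trimethyl-8-methylidene-trans-decalin-3-ol
Product: 10 (5S,6R,9R,10S)-6-(tert-butyldimethylsilyloxy)-9-[(tert-butyldimethylsilyloxy)methyl]-4,4,10-trimethyl-8-methylidene-trans-decalin-3-ol
Conditions: TBSCl (1.05 equiv), imidazole, CH2Cl2, 0 °C
Reagents that add atoms: tert-butyldimethylsilyl chloride, CC(C)(C)[Si](C)(C)Cl
Why: Selective silylation of the primary alcohol over the neopentyl-type secondary 3-hydroxyl flanked by the gem-dimethyl carbon.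

**Step 8**
Reactants: 10 (5S,6R,9R,10S)-6-(tert-butyldimethylsilyloxy)-9-[(tert-butyldimethylsilyloxy)methyl]-4,4,10-trimethyl-8-methylidene-trans-decalin-3-ol
Product: 11 (5S,6R,9R,10S)-6-(tert-butyldimethylsilyloxy)-9-[(tert-butyldimethylsilyloxy)methyl]-4,4,10-trimethyl-8-methylidene-trans-decalin-3-one
Conditions: Dess–Martin periodinane, NaHCO3, CH2Cl2, 25 °C
Reagents that add atoms: none
Why: Dess–Martin oxidation of the secondary alcohol under neutral conditions converges both C-3 epimers to one ketone and leaves alkene and silyl ethers intact.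

**Step 9**
Reactants: 11 (5S,6R,9R,10S)-6-(tert-butyldimethylsilyloxy)-9-[(tert-butyldimethylsilyloxy)methyl]-4,4,10-trimethyl-8-methylidene-trans-decalin-3-one
Product: 13 2-[(1S,2S,3R,6R)-6-(tert-butyldimethylsilyloxy)-3-[(tert-butyldimethylsilyloxy)methyl]-2-(carboxymethyl)-2-methyl-4-methylidenecyclohexyl]-2-methylpropanoic acid, via diosphenol 12 (not isolated)
Conditions: O2 (1 atm), t-BuOK, t-BuOH, 25 °C; then 30% H2O2, 0 °C; aq. HCl work-up
Reagents that add atoms: dioxygen, O=O; hydrogen peroxide, OO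
Why: Base-mediated autoxidation of the 3-ketone, which can enolise only toward C-2, gives the diosphenol, and alkaline peroxide cleaves this 1,2-dicarbonyl (the classical ring A 2,3-seco cleavage), so ring A is cut into the C-2 and C-3 acids without touching any stereocentre.

**Step 10**
Reactants: 13 2-[(1S,2S,3R,6R)-6-(tert-butyldimethylsilyloxy)-3-[(tert-butyldimethylsilyloxy)methyl]-2-(carboxymethyl)-2-methyl-4-methylidenecyclohexyl]-2-methylpropanoic acid
Product: 14 2-{(1S,5R,6S,7R,9R)-7-(tert-butyldimethylsilyloxy)-9-[(tert-butyldimethylsilyloxy)methyl]-1,5-dimethyl-3-oxo-2-oxabicyclo[3.3.1]nonan-6-yl}-2-methylpropanoic acid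
Conditions: Co(salen) [Co(C16H14N2O2), 5 mol%], N-fluoro-2,4,6-trimethylpyridinium triflate, (Me2SiH)2O, PhCF3, 25 °C
Reagents that add atoms: none
Why: Cobalt-hydride hydrogen-atom transfer with radical–polar crossover (Mukaiyama-type hydrofunctionalisation, Shigehisa hydro-acyloxylation) turns the exocyclic alkene into a tertiary C-8 cation equivalent that is trapped irreversibly by the C-2 acid tethered through C-10, so the new C–O bond is cis to C-1 and the new methyl trans (8S), the ring adopting a twist-boat, while the neopentyl C-3 acid cannot reach C-8.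

**Step 11**
Reactants: 14 2-{(1S,5R,6S,7R,9R)-7-(tert-butyldimethylsilyloxy)-9-[(tert-butyldimethylsilyloxy)methyl]-1,5-dimethyl-3-oxo-2-oxabicyclo[3.3.1]nonan-6-yl}-2-methylpropanoic acid
Product: 15 2-[(1S,5R,6S,7R,9R)-7-hydroxy-9-(hydroxymethyl)-1,5-dimethyl-3-oxo-2-oxabicyclo[3.3.1]nonan-6-yl]-2-methylpropanoic acid
Conditions: HF·pyridine, pyridine/THF, 0 → 25 °C
Reagents that add atoms: none
Why: Buffered fluoride desilylation frees both alcohols under weakly acidic, non-nucleophilic conditions that do not open or migrate the tertiary lactone.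

**Step 12**
Reactants: 15 2-[(1S,5R,6S,7R,9R)-7-hydroxy-9-(hydroxymethyl)-1,5-dimethyl-3-oxo-2-oxabicyclo[3.3.1]nonan-6-yl]-2-methylpropanoic acid
Product: 16 2-[(1S,5R,6S,7R,9S)-9-formyl-7-hydroxy-1,5-dimethyl-3-oxo-2-oxabicyclo[3.3.1]nonan-6-yl]-2-methylpropanoic acid
Conditions: TEMPO (10 mol%), PhI(OAc)2, CH2Cl2, 25 °C
Reagents that add atoms: none
Why: Oxoammonium (TEMPO) oxidation is selective for the primary alcohol over the hindered secondary one and stops at the aldehyde, whose C-9 hydrogen between two quaternary carbons does not epimerise under these neutral conditions.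

**Step 13**
Reactants: 16 2-[(1S,5R,6S,7R,9S)-9-formyl-7-hydroxy-1,5-dimethyl-3-oxo-2-oxabicyclo[3.3.1]nonan-6-yl]-2-methylpropanoic acid
Product: 17 2-{(1S,5R,6S,7R,9R)-7-hydroxy-9-[(1S)-1-hydroxy-3-oxobutyl]-1,5-dimethyl-3-oxo-2-oxabicyclo[3.3.1]nonan-6-yl}-2-methylpropanoic acid
Conditions: D-proline (30 mol%), acetone/DMSO 1:4, 25 °C
Reagents that add atoms: acetone, CC(C)=O
Why: List–Barbas proline-catalysed direct aldol reaction, in which the D-proline enamine of acetone adds to one face of the α-branched aldehyde under reagent control to give the 11S carbinol.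

**Step 14**
Reactants: 17 2-{(1S,5R,6S,7R,9R)-7-hydroxy-9-[(1S)-1-hydroxy-3-oxobutyl]-1,5-dimethyl-3-oxo-2-oxabicyclo[3.3.1]nonan-6-yl}-2-methylpropanoic acid
Product: 18 2-{(1S,5R,6S,7R,9R)-9-[(1S,3S)-1,3-dihydroxy-3-methylpent-4-en-1-yl]-7-hydroxy-1,5-dimethyl-3-oxo-2-oxabicyclo[3.3.1]nonan-6-yl}-2-methylpropanoic acid (CNP0297019.2)
Conditions: CH2=CHMgBr (5 equiv), THF, −78 °C; aq. NH4Cl
Reagents that add atoms: vinylmagnesium bromide, C=C[Mg]Br
Why: Chelation-controlled Grignard addition, in which magnesium bridges the C-11 alkoxide and the ketone and vinyl attacks the less hindered face of the six-membered chelate to give the 11,13-anti diol (13S), the methyl ketone reacting far faster than the hindered lactone at −78 °C.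

**Compound list**
1 | geranial, (2E)-3,7-dimethylocta-2,6-dienal | O=C/C=C(\C)CCC=C(C)C | starting material
2 | Chan's diene, 1-methoxy-1,3-bis(trimethylsilyloxy)buta-1,3-diene | COC(O[Si](C)(C)C)=CC(=C)O[Si](C)(C)C | starting material
3 | (5R,6E)-1-methoxy-7,11-dimethyl-1,5-bis(trimethylsilyloxy)dodeca-1,6,10-trien-3-one | COC(O[Si](C)(C)C)=CC(=O)C[C@@H](O[Si](C)(C)C)/C=C(\C)CCC=C(C)C | intermediate
4 | methyl (5R,6E)-5-hydroxy-7,11-dimethyl-3-oxododeca-6,10-dienoate | COC(=O)CC(=O)C[C@@H](O)/C=C(\C)CCC=C(C)C | intermediate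
5 | methyl (5R,6E)-5-(tert-butyldimethylsilyloxy)-7,11-dimethyl-3-oxododeca-6,10-dienoate | COC(=O)CC(=O)C[C@@H](O[Si](C)(C)C(C)(C)C)/C=C(\C)CCC=C(C)C | intermediate
6 | methyl (5R,6E)-5-(tert-butyldimethylsilyloxy)-9-(3,3-dimethyloxiran-2-yl)-7-methyl-3-oxonon-6-enoate (both oxirane epimers) | COC(=O)CC(=O)C[C@@H](O[Si](C)(C)C(C)(C)C)/C=C(\C)CCC1OC1(C)C | intermediate
7 | methyl (5S,6R,9S,10R)-6-(tert-butyldimethylsilyloxy)-3-hydroxy-4,4,10-trimethyl-8-oxo-trans-decalin-9-carboxylate (both C-3 epimers) | COC(=O)[C@@H]1C(=O)C[C@@H](O[Si](C)(C)C(C)(C)C)[C@@H]2C(C)(C)C(O)CC[C@@]12C | intermediate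
8 | methyl (5S,6R,9R,10R)-6-(tert-butyldimethylsilyloxy)-3-hydroxy-4,4,10-trimethyl-8-methylidene-trans-decalin-9-carboxylate (both C-3 epimers) | COC(=O)[C@@H]1C(=C)C[C@@H](O[Si](C)(C)C(C)(C)C)[C@@H]2C(C)(C)C(O)CC[C@@]12C | intermediate
9 | (5S,6R,9R,10S)-6-(tert-butyldimethylsilyloxy)-9-(hydroxymethyl)-4,4,10-trimethyl-8-methylidene-trans-decalin-3-ol (both C-3 epimers) | OC[C@@H]1C(=C)C[C@@H](O[Si](C)(C)C(C)(C)C)[C@@H]2C(C)(C)C(O)CC[C@@]12C | intermediate
10 | (5S,6R,9R,10S)-6-(tert-butyldimethylsilyloxy)-9-[(tert-butyldimethylsilyloxy)methyl]-4,4,10-trimethyl-8-methylidene-trans-decalin-3-ol (both C-3 epimers) | CC(C)(C)[Si](C)(C)OC[C@@H]1C(=C)C[C@@H](O[Si](C)(C)C(C)(C)C)[C@@H]2C(C)(C)C(O)CC[C@@]12C | intermediate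
11 | (5S,6R,9R,10S)-6-(tert-butyldimethylsilyloxy)-9-[(tert-butyldimethylsilyloxy)methyl]-4,4,10-trimethyl-8-methylidene-trans-decalin-3-one | CC(C)(C)[Si](C)(C)OC[C@@H]1C(=C)C[C@@H](O[Si](C)(C)C(C)(C)C)[C@@H]2C(C)(C)C(=O)CC[C@@]12C | intermediate
12 | (5S,6R,9R,10S)-6-(tert-butyldimethylsilyloxy)-9-[(tert-butyldimethylsilyloxy)methyl]-2-hydroxy-4,4,10-trimethyl-8-methylidene-trans-decal-1-en-3-one (diosphenol) | CC(C)(C)[Si](C)(C)OC[C@@H]1C(=C)C[C@@H](O[Si](C)(C)C(C)(C)C)[C@@H]2C(C)(C)C(=O)C(O)=C[C@@]12C | intermediate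
13 | 2-[(1S,2S,3R,6R)-6-(tert-butyldimethylsilyloxy)-3-[(tert-butyldimethylsilyloxy)methyl]-2-(carboxymethyl)-2-methyl-4-methylidenecyclohexyl]-2-methylpropanoic acid | CC(C)(C)[Si](C)(C)OC[C@@H]1C(=C)C[C@@H](O[Si](C)(C)C(C)(C)C)[C@H](C(C)(C)C(=O)O)[C@@]1(C)CC(=O)O | intermediate
14 | 2-{(1S,5R,6S,7R,9R)-7-(tert-butyldimethylsilyloxy)-9-[(tert-butyldimethylsilyloxy)methyl]-1,5-dimethyl-3-oxo-2-oxabicyclo[3.3.1]nonan-6-yl}-2-methylpropanoic acid | CC(C)(C)[Si](C)(C)OC[C@H]1[C@]2(C)CC(=O)O[C@@]1(C)C[C@@H](O[Si](C)(C)C(C)(C)C)[C@@H]2C(C)(C)C(=O)O | intermediate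
15 | 2-[(1S,5R,6S,7R,9R)-7-hydroxy-9-(hydroxymethyl)-1,5-dimethyl-3-oxo-2-oxabicyclo[3.3.1]nonan-6-yl]-2-methylpropanoic acid | OC[C@H]1[C@]2(C)CC(=O)O[C@@]1(C)C[C@@H](O)[C@@H]2C(C)(C)C(=O)O | intermediate
16 | 2-[(1S,5R,6S,7R,9S)-9-formyl-7-hydroxy-1,5-dimethyl-3-oxo-2-oxabicyclo[3.3.1]nonan-6-yl]-2-methylpropanoic acid | O=C[C@H]1[C@]2(C)CC(=O)O[C@@]1(C)C[C@@H](O)[C@@H]2C(C)(C)C(=O)O | intermediate
17 | 2-{(1S,5R,6S,7R,9R)-7-hydroxy-9-[(1S)-1-hydroxy-3-oxobutyl]-1,5-dimethyl-3-oxo-2-oxabicyclo[3.3.1]nonan-6-yl}-2-methylpropanoic acid | CC(=O)C[C@H](O)[C@H]1[C@]2(C)CC(=O)O[C@@]1(C)C[C@@H](O)[C@@H]2C(C)(C)C(=O)O | intermediate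
18 | 2-{(1S,5R,6S,7R,9R)-9-[(1S,3S)-1,3-dihydroxy-3-methylpent-4-en-1-yl]-7-hydroxy-1,5-dimethyl-3-oxo-2-oxabicyclo[3.3.1]nonan-6-yl}-2-methylpropanoic acid | C=C[C@@](C)(O)C[C@H](O)[C@H]1[C@]2(C)CC(=O)O[C@@]1(C)C[C@@H](O)[C@@H]2C(C)(C)C(=O)O | target

**Totals**
Total step count: 14. Longest linear sequence: 14 steps (fully linear from geranial).

**Steps most likely to fail and their fallbacks**

Step 4 (bicyclization). The risks are O-alkylation by the keto ester enol, ionisation of the allylic silyl ether, or poor control by C-6. The fallback sets out from 5 and comes back at 10, replacing the cationic cascade by a radical one with an alkene terminus. Compound 5 is treated with NaH and ClP(O)(OEt)2 to give methyl (2Z,5R,6E)-5-(tert-butyldimethylsilyloxy)-3-(diethoxyphosphoryloxy)-7,11-dimethyldodeca-2,6,10-trienoate F1. Me2CuLi converts this with retention into methyl (2E,5R,6E)-5-(tert-butyldimethylsilyloxy)-3,7,11-trimethyldodeca-2,6,10-trienoate F2. i-Bu2AlH reduces the ester to the allylic alcohol (2E,5R,6E)-5-(tert-butyldimethylsilyloxy)-3,7,11-trimethyldodeca-2,6,10-trien-1-ol F3, TBSCl/imidazole gives its bis-silyl ether F4, and mCPBA gives the terminal epoxide F5. Cp2TiCl (trivalent titanium, made from Cp2TiCl2 and Mn in THF) opens the oxirane homolytically, and the 6-endo/6-endo radical cascade ends by loss of hydrogen from the titanium-bound C-8 centre. This delivers the exocyclic alkene 10 directly, so steps 5 to 7 are not needed.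

Step 5 (methylenation of a hindered β-keto ester). The fallback sets out from 7 and comes back at 8 by a Peterson olefination. Me3SiCH2MgCl with CeCl3 (THF, −78 °C) adds to the ketone without enolisation to give methyl 6-(tert-butyldimethylsilyloxy)-3,8-dihydroxy-4,4,10-trimethyl-8-[(trimethylsilyl)methyl]-trans-decalin-9-carboxylate F6. BF3·OEt2 (or KH) then eliminates silanol to give 8.

Step 10 (closure of the strained bridged lactone). The risk is alkene isomerisation into the ring instead of capture by the acid. The fallback sets out from 13 and comes back at 14 by a polar halolactonization followed by radical dehalogenation. I2 and NaHCO3 in MeCN give the kinetic iodolactone 2-{7-(tert-butyldimethylsilyloxy)-9-[(tert-butyldimethylsilyloxy)methyl]-1-(iodomethyl)-5-methyl-3-oxo-2-oxabicyclo[3.3.1]nonan-6-yl}-2-methylpropanoic acid F7, in which the carboxylate again attacks C-8 from its own face. Bu3SnH/AIBN then reduces the CH2I group to the C-17 methyl, giving 14.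

**Further compounds**
F1 | step 4 | methyl (2Z,5R,6E)-5-(tert-butyldimethylsilyloxy)-3-(diethoxyphosphoryloxy)-7,11-dimethyldodeca-2,6,10-trienoate | COC(=O)/C=C(\OP(=O)(OCC)OCC)C[C@@H](O[Si](C)(C)C(C)(C)C)/C=C(\C)CCC=C(C)C
F2 | step 4 | methyl (2E,5R,6E)-5-(tert-butyldimethylsilyloxy)-3,7,11-trimethyldodeca-2,6,10-trienoate | COC(=O)/C=C(\C)C[C@@H](O[Si](C)(C)C(C)(C)C)/C=C(\C)CCC=C(C)C
F3 | step 4 | (2E,5R,6E)-5-(tert-butyldimethylsilyloxy)-3,7,11-trimethyldodeca-2,6,10-trien-1-ol | OC/C=C(\C)C[C@@H](O[Si](C)(C)C(C)(C)C)/C=C(\C)CCC=C(C)C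
F4 | step 4 | (2E,5R,6E)-1,5-bis(tert-butyldimethylsilyloxy)-3,7,11-trimethyldodeca-2,6,10-triene | CC(C)(C)[Si](C)(C)OC/C=C(\C)C[C@@H](O[Si](C)(C)C(C)(C)C)/C=C(\C)CCC=C(C)C
F5 | step 4 | (2E,5R,6E)-1,5-bis(tert-butyldimethylsilyloxy)-9-(3,3-dimethyloxiran-2-yl)-3,7-dimethylnona-2,6-diene (both oxirane epimers) | CC(C)(C)[Si](C)(C)OC/C=C(\C)C[C@@H](O[Si](C)(C)C(C)(C)C)/C=C(\C)CCC1OC1(C)C
F6 | step 5 | methyl 6-(tert-butyldimethylsilyloxy)-3,8-dihydroxy-4,4,10-trimethyl-8-[(trimethylsilyl)methyl]-trans-decalin-9-carboxylate (ring centres as in 7) | COC(=O)[C@@H]1C(O)(C[Si](C)(C)C)C[C@@H](O[Si](C)(C)C(C)(C)C)[C@@H]2C(C)(C)C(O)CC[C@@]12C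
F7 | step 10 | 2-{7-(tert-butyldimethylsilyloxy)-9-[(tert-butyldimethylsilyloxy)methyl]-1-(iodomethyl)-5-methyl-3-oxo-2-oxabicyclo[3.3.1]nonan-6-yl}-2-methylpropanoic acid (ring centres as in 14) | CC(C)(C)[Si](C)(C)OC[C@H]1[C@]2(C)CC(=O)O[C@@]1(CI)C[C@@H](O[Si](C)(C)C(C)(C)C)[C@@H]2C(C)(C)C(=O)O
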